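## Analysis of the target

The target is an indole, a benzene ring fused to a pyrrole ring, with a methyl group on N1, bromine on C2, a dimethylaminomethyl arm on C3 and bromines on C5 and C6. It has no stereocentre and no double-bond or axial isomerism, so the problem is one of regiochemistry and functional-group tolerance only. The C3 arm is a gramine unit: the C3–CH2–N bond ionises easily to a 3-methyleneindoleninium ion, and the basic tertiary amine is readily N-halogenated or oxidised by electrophilic halogen. The three C–Br bonds rule out organolithium chemistry on the assembled skeleton and limit palladium chemistry. The 5,6-dibromo pattern is not what electrophilic bromination of an indole delivers, so both benzo bromines should come from a pre-halogenated benzene. The difficult point is placing bromine on C2 next to the labile C3 arm. The strategy rests on the C2–C3 edge of the pyrrole ring: these two carbons map onto the two sp carbons of a propargylic amine, with C3 already carrying CH2NMe2 and C2 carrying a silyl placeholder for bromine, while N1, C7a and C3a, with the N-methyl group and both benzo bromines, come from an ortho-iodoaniline.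

## Retrosynthetic reasoning

**C2–Br of 12.** The last bond made is C2–Br, traced back to the C2–Si bond of 9. Metalation at C2 is excluded by the C5 and C6 bromines, and direct electrophilic bromination with a free amine on the side chain would have to choose among C2, the benzo positions and the nitrogen lone pair. A silyl group at C2 directs the electrophile to its own carbon and leaves more readily than a proton. The forward reaction must exchange silicon for bromine while the side-chain nitrogen is masked as its ammonium salt 10; the product forms as salt 11 and is then set free.

**N1–C2 and C3–C3a of 9.** Cutting these two pyrrole bonds gives the iodoaniline 4 and the silylalkyne 8. The cut divides the molecule into a benzene piece holding N1, the N-methyl group and both bromines, and a three-carbon piece holding the whole side chain; no other pair of cuts leaves both halves this simple. The gain is one ring and two skeletal bonds in one operation, and the aminomethyl arm never has to be built on the indole by electrophilic chemistry. The forward reaction needs palladium to enter only the carbon–iodine bond, the alkyne to insert with silicon ending at C2, and nitrogen to close the ring.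

**C(sp)–Si of 8.** This bond is cut to the propargylic amine 5 and the chlorosilane 6, joined through the acetylide 7. The terminal C–H is the only acidic site of 5, so the union is unambiguous.

**N–CH3 of 4.** The methyl carbon is traced to the formyl carbon of formanilide 3, and 3 to the primary aniline 2. One carbon attached at the amide level guarantees mono-substitution, which direct alkylation of 2 would not. The forward reduction must leave three carbon–halogen bonds intact.

**C–I of 2.** The iodine is removed to give the dibromoaniline 1. The amino group directs ortho and para; the para position carries bromine, and one of the two ortho positions is flanked by bromine, so electrophilic iodination should go to the open ortho carbon, which is the one required.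

## Alternatives that were turned down

Alternative 1: The benzene ring is cut at C4–C5 and C6–C7. The precursors are the pyrrole-fused pyranone methyl 1-methyl-5-oxo-1,5-dihydropyrano[3,4-b]pyrrole-3-carboxylate (A1), which holds a diene locked in its lactone ring, and bis(trimethylsilyl)acetylene (A2). On heating, a [4+2] cycloaddition of A1 and A2 followed by loss of the lactone bridge as gas would give methyl 1-methyl-5,6-bis(trimethylsilyl)indole-3-carboxylate (A3).
- For: the dienophile A2 is symmetric, so C5 and C6 pose no regiochemical question, and both silyl groups of A3 mark the bromine positions. No transition metal is involved, so no discrimination between carbon–halogen bonds is needed; on that point it is stronger than the chosen route.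
- Against: A1 needs several steps from simple pyrrole building blocks, and its unsubstituted diene termini demand a formyl-level ring closure. A2 is a hindered, unactivated dienophile, so forcing temperatures are expected. After A3, four adjustments remain: two ipso brominations (the second ortho to a new bromine, with protodesilylation competing), bromination at C2, and conversion of the C3 ester to the amine in the presence of three C–Br bonds.
- Comparison: well over ten steps against six. The chosen strategy relies on a chemoselective palladium insertion, and in return buys both benzo bromines in the starting aniline and the complete side chain in the alkyne.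

Alternative 2: The benzene ring is cut at C3a–C4 and C7–C7a. The precursors are 3,4-dibromothiophene 1,1-dioxide (A4), an electron-poor diene, and the cyclic ketene N,S-acetal 1-methyl-5-(methylsulfanyl)-1,3-dihydro-2H-pyrrol-2-one (A5). Cycloaddition of A4 and A5, cheletropic loss of the sulfone bridge and elimination of the methylthio group as its thiol would give 5,6-dibromo-1-methylindolin-2-one (A6). In A6 the benzene ring is complete and the lactam carbonyl marks C2.
- For: the symmetric diene A4 carries both bromines, so the 5,6-pattern of A6 is fixed. The endgame from A6 is short: a Vilsmeier-type bromoformylation of the lactam should give 2,5,6-tribromo-1-methylindole-3-carbaldehyde (A7), with C2–Br and the C3 carbon placed in one operation. Reductive amination of A7 with the secondary amine then completes the target. This avoids a silicon detour and any electrophilic bromine near a basic amine, and on this point the route through A6 and A7 is stronger than the last step of the chosen route.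
- Against: A4 needs a strong oxidation of the dibromothiophene and is prone to self-condensation on heating. A5 is a non-aromatic tautomer whose double bond can move into conjugation with the carbonyl, and it takes several steps from the imide. The pairing of these two partners has no close analogy, so the whole risk sits in the step that makes A6, reached only after two separate partner syntheses.
- Comparison: the chosen strategy places its risk in an annulation of established type between partners made in three steps and one step. In place of the short endgame from A6 through A7 it offers a shorter sequence overall.

Alternative 3: Only C5–C6 is cut. The precursor is the enediyne methyl 4,5-bis(bromoethynyl)-1-methylpyrrole-2-carboxylate (A8). Thermal Bergman cycloaromatisation of A8, with the C4/C7 diradical quenched by a hydrogen-atom donor, would give methyl 5,6-dibromo-1-methylindole-2-carboxylate (A9).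
- For: both bromines of A8 sit on the alkyne termini and so arrive exactly at C5 and C6 of A9. The ring-forming step is metal-free, so again no carbon–halogen discrimination at a metal is required.
- Against: in A8 the five-membered heteroarene holds the alkyne termini far apart, and the terminal halogens add steric repulsion as the new bond forms. The barrier is therefore high, and the temperature needed is one at which the bromoalkynes of A8 decompose. Aryl radicals next to C–Br bonds in a hydrogen-donor medium invite radical-chain debromination and polymerisation. A9 then has an ester at C2 where bromine must stand and nothing at C3, so hydrolysis, decarboxylation, a Mannich reaction and a C2 bromination still follow.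
- Comparison: more than ten steps with the weakest key step of the four. The chosen strategy uses a catalytic ring closure below 100 °C that places both pyrrole substituents directly.

Key step: step 5

Remark: the target has no stereocentre, so no name or SMILES carries a descriptor; 1, 5 and 6 are taken as catalogue chemicals.

Step 1
Reactants: 1 3,4-dibromoaniline
Product: 2 4,5-dibromo-2-iodoaniline
Conditions: ICl (1.05 equiv), NaHCO3, CH2Cl2/MeOH, 0 °C to rt
Reagents that add atoms: iodine monochloride, ClI
Why: Electrophilic aromatic iodination directed by the amino group; the para position is blocked by bromine and the ortho position between nitrogen and bromine is shielded, so iodine should enter the open ortho carbon, which gives the 2-iodo-4,5-dibromo pattern. The two bromines deactivate the ring enough that one equivalent of ICl should stop at the mono-iodide, and NaHCO3 takes up the HCl.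

Step 2
Reactants: 2 4,5-dibromo-2-iodoaniline
Product: 3 N-(4,5-dibromo-2-iodophenyl)formamide
Conditions: HCO2H, Ac2O, 55 °C (forms acetic formic anhydride); then 2, THF, 0 °C to rt
Reagents that add atoms: acetic formic anhydride, CC(=O)OC=O
Why: N-Acylation of a weakly nucleophilic aniline by a mixed anhydride, which transfers its formyl group because the formyl carbonyl is the less hindered and more electrophilic one. The formyl carbon is the future N-methyl carbon and ensures that exactly one carbon is attached to nitrogen.

Step 3
Reactants: 3 N-(4,5-dibromo-2-iodophenyl)formamide
Product: 4 4,5-dibromo-2-iodo-N-methylaniline
Conditions: BH3·SMe2 (2.5 equiv), THF, 0 °C to reflux; MeOH, reflux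
Reagents that add atoms: none
Why: Borane reduction of a secondary amide to the amine: the electrophilic borane binds the formyl oxygen, delivers hydride, and after B–O cleavage to the iminium stage delivers a second hydride, so the N-methylaniline should form without any dialkylation. Aryl iodide and aryl bromides are inert to BH3, which is why it is preferred to LiAlH4 here.

Step 4
Reactants: 5 N,N-dimethylprop-2-yn-1-amine; 6 chlorotriethylsilane
Product: 8 N,N-dimethyl-3-(triethylsilyl)prop-2-yn-1-amine, via lithium acetylide 7 (not isolated)
Conditions: n-BuLi (1.05 equiv), THF, −78 °C; then Et3SiCl, −78 °C to rt
Reagents that add atoms: none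
Why: Deprotonation of the terminal alkyne by n-BuLi and C-silylation of the acetylide 7 by substitution at silicon; the tertiary amine is a spectator. The silyl group is the regiocontrol element of step 5 and the placeholder for the C2 bromine.

Step 5
Reactants: 4 4,5-dibromo-2-iodo-N-methylaniline; 8 N,N-dimethyl-3-(triethylsilyl)prop-2-yn-1-amine
Product: 9 5,6-dibromo-1-methyl-2-(triethylsilyl)gramine
Conditions: Pd(OAc)2 (5 mol %), LiCl (1 equiv), Na2CO3 (3 equiv), 8 (2 equiv), DMF, 90 °C, argon
Reagents that add atoms: none
Why: Larock heteroannulation of an ortho-iodoaniline with an internal silylalkyne, a known reaction type applied here to a dibrominated N-methylaniline and an amino alkyne. Pd(OAc)2 is reduced in the flask to chloride-ligated zerovalent palladium, which inserts into the C–I bond of 4; the alkyne 8 then inserts syn into the aryl–palladium bond so that the aryl carbon (future C3a) bonds to the alkyne carbon carrying CH2NMe2 (future C3) and palladium sits on the silicon-bearing carbon (future C2). The N-methylamino group displaces halide on divalent palladium, with carbonate taking up HI, to give a six-membered aza-palladacycle, and C–N reductive elimination forms N1–C2 and returns zerovalent palladium. The pyrrole ring is thus closed as a formal [3+2] annulation by reductive elimination with contraction from a six-membered metallacycle to the five-membered ring, not by endo attack of nitrogen on the alkyne. No stereocentre is formed. Two selectivities are needed: the regiochemistry of insertion, secured by the bulk of SiEt3, which prefers the position next to the long forming C–Pd bond over the short forming C–C bond and so ends at C2; and reaction at C–I only, secured by the much faster oxidative addition of an aryl iodide to phosphine-free palladium at 90 °C, under which the aryl bromides of 4 and 9 should stay intact. Triethylsilyl is used instead of trimethylsilyl because it resists carbonate-induced protodesilylation in hot DMF, and LiCl is held at one equivalent because chloride is needed on palladium but an excess slows the annulation.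

Step 6
Reactants: 9 5,6-dibromo-1-methyl-2-(triethylsilyl)gramine
Product: 12 2,5,6-tribromo-1-methylgramine, via 2-silylgramine trifluoroacetate salt 10 (not isolated), via tribromogramine trifluoroacetate salt 11 (not isolated)
Conditions: CF3CO2H (1.05 equiv), CH2Cl2, 0 °C; NBS (1.05 equiv), −20 to 0 °C, dark; aq. NaOH work-up
Reagents that add atoms: N-bromosuccinimide, O=C1CCC(=O)N1Br
Why: Ipso bromodesilylation of a 2-silylindole by NBS, a known electrophilic substitution: attack of electrophilic bromine at C2 gives a C3 cation stabilised by the adjacent C–Si bond (or attack at C3 is followed by a 1,2-shift of bromine), and loss of the silyl group restores the indole with bromine where silicon stood. One equivalent of CF3CO2H is added first so that the side-chain nitrogen is protonated in 10: the ammonium ion cannot be N-brominated or oxidised, cannot depart as an iminium ion after attack at C3, and consumes the strong acid so that none is left for protodesilylation. Aqueous base then liberates 12 from its salt 11.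

Compound list

1 | 3,4-dibromoaniline | Nc1ccc(Br)c(Br)c1 | starting material
2 | 4,5-dibromo-2-iodoaniline | Nc1cc(Br)c(Br)cc1I | intermediate
3 | N-(4,5-dibromo-2-iodophenyl)formamide | O=CNc1cc(Br)c(Br)cc1I | intermediate
4 | 4,5-dibromo-2-iodo-N-methylaniline | CNc1cc(Br)c(Br)cc1I | intermediate
5 | N,N-dimethylprop-2-yn-1-amine (N,N-dimethylpropargylamine) | C#CCN(C)C | starting material
6 | chlorotriethylsilane | CC[Si](Cl)(CC)CC | starting material
7 | [3-(dimethylamino)prop-1-yn-1-yl]lithium (lithium acetylide of 5) | [Li]C#CCN(C)C | intermediate
8 | N,N-dimethyl-3-(triethylsilyl)prop-2-yn-1-amine | CN(C)CC#C[Si](CC)(CC)CC | intermediate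
9 | 5,6-dibromo-1-methyl-2-(triethylsilyl)gramine, 1-[5,6-dibromo-1-methyl-2-(triethylsilyl)-1H-indol-3-yl]-N,N-dimethylmethanamine | CN(C)Cc1c([Si](CC)(CC)CC)n(C)c2cc(Br)c(Br)cc12 | intermediate
10 | trifluoroacetate salt of 9 | C[NH+](C)Cc1c([Si](CC)(CC)CC)n(C)c2cc(Br)c(Br)cc12.[O-]C(=O)C(F)(F)F | intermediate
11 | trifluoroacetate salt of 12 | C[NH+](C)Cc1c(Br)n(C)c2cc(Br)c(Br)cc12.[O-]C(=O)C(F)(F)F | intermediate
12 | 2,5,6-tribromo-1-methylgramine, 1-(2,5,6-tribromo-1-methyl-1H-indol-3-yl)-N,N-dimethylmethanamine | CN(C)Cc1c(Br)n(C)c2cc(Br)c(Br)cc12 | target

Total step count: 6. Longest linear sequence: 5 steps (steps 1, 2, 3, 5 and 6); step 4 is a one-step branch that supplies the alkyne.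

Steps least certain to work

**Step 5 (key step).** The basic propargylic amine can compete with the alkyne π-system for palladium, and the silylalkyne is bulky, so alkyne insertion may be slow. A long-lived arylpalladium species then invites hydrodeiodination, and if the temperature is raised to compensate, oxidative addition at the C–Br bonds of substrate and product with oligomerisation.

Fallback (sets out from 4, returns at 12): the basic alkyne is replaced by commercial 3-(trimethylsilyl)prop-2-yn-1-ol, a neutral partner of the kind most used in this annulation, and nitrogen is introduced after the ring is made. Annulation of 4 under the conditions of step 5 should give [5,6-dibromo-1-methyl-2-(trimethylsilyl)-1H-indol-3-yl]methanol F1. MeSO2Cl and Et3N in CH2Cl2 at −20 °C convert it into the mesylate [5,6-dibromo-1-methyl-2-(trimethylsilyl)-1H-indol-3-yl]methyl methanesulfonate F2, which is not isolated but treated at once with Me2NH in THF to give 5,6-dibromo-1-methyl-2-(trimethylsilyl)gramine F3. Protonation with CF3CO2H gives 5,6-dibromo-1-methyl-2-(trimethylsilyl)gramine trifluoroacetate salt F4, which NBS should convert into 11 and aqueous base into 12, as in step 6.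

**Step 6.** The triethylsilyl group is wedged between the N-methyl group and the ammoniomethyl arm, so ipso attack at C2 may be slow. Bromination on the benzo ring, oxidation at nitrogen where protonation is incomplete, or acid-induced protodesilylation could then compete.

Fallback (sets out from 9, returns at 12): silicon is first replaced by hydrogen, and bromine is then introduced by ordinary electrophilic substitution at the free C2 position. Bu4NF in THF at 60 °C should give 5,6-dibromo-1-methylgramine F5. Its salt, 5,6-dibromo-1-methylgramine trifluoroacetate salt F6, formed in the flask with CF3CO2H in CH2Cl2, is brominated with NBS at 0 °C. A 3-alkyl-1-methylindole is attacked at C3 and the bromine shifts to C2 with loss of a proton, which should give 11 and, after aqueous base, 12.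

**Step 3.** The boron-bound hemiaminal formed after the first hydride transfer can collapse by N–C cleavage instead of C–O cleavage, because the electron-poor, ortho-iodinated aniline nitrogen is a good leaving group. That deformylation would return 2 in place of the N-methyl compound.

Fallback (sets out from 3, returns at 4): the methyl group is attached by alkylation instead of reduction. MeI and Cs2CO3 in DMF at rt should give N-(4,5-dibromo-2-iodophenyl)-N-methylformamide F7, in which the formyl group guarantees mono-methylation. NaOH in aqueous EtOH at reflux then removes the formyl group to give 4.

Further compounds

F1 | step 5 | [5,6-dibromo-1-methyl-2-(trimethylsilyl)-1H-indol-3-yl]methanol | OCc1c([Si](C)(C)C)n(C)c2cc(Br)c(Br)cc12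
F2 | step 5 | [5,6-dibromo-1-methyl-2-(trimethylsilyl)-1H-indol-3-yl]methyl methanesulfonate | CS(=O)(=O)OCc1c([Si](C)(C)C)n(C)c2cc(Br)c(Br)cc12
F3 | step 5 | 5,6-dibromo-1-methyl-2-(trimethylsilyl)gramine | CN(C)Cc1c([Si](C)(C)C)n(C)c2cc(Br)c(Br)cc12
F4 | step 5 | 5,6-dibromo-1-methyl-2-(trimethylsilyl)gramine trifluoroacetate salt | C[NH+](C)Cc1c([Si](C)(C)C)n(C)c2cc(Br)c(Br)cc12.[O-]C(=O)C(F)(F)F
F5 | step 6 | 5,6-dibromo-1-methylgramine | CN(C)Cc1cn(C)c2cc(Br)c(Br)cc12
F6 | step 6 | 5,6-dibromo-1-methylgramine trifluoroacetate salt | C[NH+](C)Cc1cn(C)c2cc(Br)c(Br)cc12.[O-]C(=O)C(F)(F)F
F7 | step 3 | N-(4,5-dibromo-2-iodophenyl)-N-methylformamide | O=CN(C)c1cc(Br)c(Br)cc1I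
A1 | alternative 1 | methyl 1-methyl-5-oxo-1,5-dihydropyrano[3,4-b]pyrrole-3-carboxylate | COC(=O)C1=CN(C)C2=COC(=O)C=C12
A2 | alternative 1 | bis(trimethylsilyl)acetylene | C[Si](C)(C)C#C[Si](C)(C)C
A3 | alternative 1 | methyl 1-methyl-5,6-bis(trimethylsilyl)indole-3-carboxylate | COC(=O)c1cn(C)c2cc([Si](C)(C)C)c([Si](C)(C)C)cc12
A4 | alternative 2 | 3,4-dibromothiophene 1,1-dioxide | O=S1(=O)C=C(Br)C(Br)=C1
A5 | alternative 2 | 1-methyl-5-(methylsulfanyl)-1,3-dihydro-2H-pyrrol-2-one | CSC1=CCC(=O)N1C
A6 | alternative 2 | 5,6-dibromo-1-methylindolin-2-one | CN1C(=O)Cc2cc(Br)c(Br)cc12
A7 | alternative 2 | 2,5,6-tribromo-1-methylindole-3-carbaldehyde | O=Cc1c(Br)n(C)c2cc(Br)c(Br)cc12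
A8 | alternative 3 | methyl 4,5-bis(bromoethynyl)-1-methylpyrrole-2-carboxylate | COC(=O)c1cc(C#CBr)c(C#CBr)n1C
A9 | alternative 3 | methyl 5,6-dibromo-1-methylindole-2-carboxylate | COC(=O)c1cc2cc(Br)c(Br)cc2n1C
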